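**Strategy.** Everything rests on cutting the two bonds that join the halves at neighbouring arene carbons of the chromene, C7–O and C8–C(=O). Because the C7 hydroxyl and the C8 acyl group are ortho on the benzo ring, and C8 sits beside the oxygen-bearing C8a, a C7–C8 aryne can accept the carboxylate oxygen at C7 and the acyl carbon at C8 of an intact carboxylic acid in one operation, with nothing left to do afterwards. Its precursors are the stereodefined cyclohexene acid 16, made by a boat Ireland–Claisen rearrangement of a cis-4,6-disubstituted 6-alkenyl δ-lactone, and the 8-silyl-7-triflyloxychromene 26, whose silicon first blocks C2 of the resorcinol.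

Key step: step 12

Assumption: (DHQ)2AQN is taken to deliver the (R)-half-ester 7 in step 3; if the sense proves opposite, the pseudo-enantiomeric (DHQD)2AQN is used with no other change.

**Step 1**
Reactants: 1 prenyl bromide; 2 1-propynylmagnesium bromide
Product: 3 6-methylhept-5-en-2-yne
Conditions: CuBr·SMe2 (5 mol %), THF, 0 °C to rt
Reagents that add atoms: none
Why: Copper-catalysed SN2 coupling of an alkynyl Grignard reagent with an allylic bromide should occur at the unhindered CH2 terminus of the prenyl unit and leave the trisubstituted alkene in place.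

**Step 2**
Reactants: 3 6-methylhept-5-en-2-yne
Product: 5 (E)-2-iodo-6-methylhepta-2,5-diene, via alkenylzirconocene chloride 4 (not isolated)
Conditions: Cp2Zr(H)Cl (1.5 equiv), THF, rt to 40 °C; I2, 0 °C
Reagents that add atoms: iodine, II
Why: Hydrozirconation is a syn addition whose regiochemistry, once equilibrated by excess hydride, should place zirconium beside the smaller methyl group, and iodinolysis with retention then fixes the E geometry (iodine trans to the CH2 chain).

**Step 3**
Reactants: 6 3-phenylglutaric anhydride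
Product: 7 (R)-5-methoxy-5-oxo-3-phenylpentanoic acid
Conditions: (DHQ)2AQN (10 mol %), MeOH (10 equiv), Et2O, −40 °C
Reagents that add atoms: methanol, CO
Why: Cinchona-alkaloid-catalysed enantioselective methanolysis (desymmetrisation of a prochiral anhydride) differentiates the two enantiotopic carbonyls and so sets the benzylic stereocentre, the later C6.

**Step 4**
Reactants: 7 (R)-5-methoxy-5-oxo-3-phenylpentanoic acid; 5 (E)-2-iodo-6-methylhepta-2,5-diene
Product: 11 methyl (3R,6E)-6,10-dimethyl-5-oxo-3-phenylundeca-6,9-dienoate, via acid chloride 8 (not isolated), via alkenyllithium 9 (not isolated), via alkenylzinc chloride 10 (not isolated)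
Conditions: 7, (COCl)2, DMF (cat.), CH2Cl2, 0 °C to rt, evaporate; 5, t-BuLi (2 equiv), Et2O, −78 °C, then ZnCl2, THF; combine, Pd(PPh3)4 (5 mol %), THF, 0 °C to rt
Reagents that add atoms: none
Why: Negishi acylation: the acid chloride couples under palladium catalysis with the alkenylzinc made by iodine–lithium exchange and transmetalation, both with retention of alkene geometry, while the methyl ester and the stereocentre are untouched.

**Step 5**
Reactants: 11 methyl (3R,6E)-6,10-dimethyl-5-oxo-3-phenylundeca-6,9-dienoate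
Product: 13 (4R,6R)-6-[(2E)-6-methylhepta-2,5-dien-2-yl]-4-phenyloxan-2-one, via hydroxy ester 12 (not isolated)
Conditions: (S)-2-methyl-CBS-oxazaborolidine (0.2 equiv), catecholborane (1.5 equiv), toluene, −78 °C; then pyridinium p-toluenesulfonate (cat.), toluene, 60 °C
Reagents that add atoms: none
Why: Corey–Bakshi–Shibata reduction, in which the α-branched alkenyl arm is the large group so that the (S)-catalyst should give the (R)-allylic alcohol under reagent control, followed by acid-catalysed lactonisation of the δ-hydroxy ester to the 4,6-cis (diequatorial) lactone, the stage at which a minor diastereomer can be removed.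

**Step 6**
Reactants: 13 (4R,6R)-6-[(2E)-6-methylhepta-2,5-dien-2-yl]-4-phenyloxan-2-one
Product: 16 (1R,2S,6R)-3-methyl-2-(3-methylbut-2-en-1-yl)-6-phenylcyclohex-3-ene-1-carboxylic acid, via silyl ketene acetal 14 (not isolated), via silyl ester 15 (not isolated)
Conditions: LiN(i-Pr)2, TMSCl/Et3N, THF, −78 °C; toluene, 105 °C; 1 M HCl
Reagents that add atoms: none
Why: Ireland–Claisen rearrangement of a lactone silyl ketene acetal, which in a six-membered ring must pass through a boat transition state: the new C1–C2 bond forms on the lactone face that carries the alkenyl group, so the cis lactone puts the carboxyl trans to phenyl, the E alkene puts prenyl cis to the carboxyl, and C6 is carried through unchanged.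

**Step 7**
Reactants: 17 5-methoxyresorcinol
Product: 18 5-methoxy-1,3-phenylene bis(N-isopropylcarbamate)
Conditions: i-PrNCO (2.4 equiv), Et3N (cat.), CH2Cl2, rt
Reagents that add atoms: isopropyl isocyanate, CC(C)N=C=O
Why: Base-catalysed addition of the phenols to an isocyanate (carbamoylation) installs two identical directing groups that can later be removed without acid.

**Step 8**
Reactants: 18 5-methoxy-1,3-phenylene bis(N-isopropylcarbamate)
Product: 22 5-methoxy-2-(trimethylsilyl)-1,3-phenylene bis(N-isopropylcarbamate), via N-silyl carbamate 19 (not isolated), via aryllithium 20 (not isolated), via N-silyl arylsilane 21 (not isolated)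
Conditions: TBSOTf (2.2 equiv), TMEDA, Et2O, 0 °C to rt; n-BuLi (3.3 equiv), TMEDA, −78 °C; TMSCl; aq NaHSO4
Reagents that add atoms: chlorotrimethylsilane, C[Si](C)(C)Cl
Why: Directed ortho-metalation: after in situ N-silylation the two flanking carbamates direct lithiation cooperatively to C2, the aryllithium is silylated, and the N-silyl groups are lost on work-up.

**Step 9**
Reactants: 22 5-methoxy-2-(trimethylsilyl)-1,3-phenylene bis(N-isopropylcarbamate)
Product: 23 5-methoxy-2-(trimethylsilyl)benzene-1,3-diol
Conditions: Et2NH (4 equiv), DBU (3 equiv), MeCN, 40 °C; aq NH4Cl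
Reagents that add atoms: none
Why: Secondary aryl carbamates cleave under mild base by E1cB loss of isopropyl isocyanate, which diethylamine traps as a urea, so the acid-labile aryl–silicon bond between two phenols never meets acid.

**Step 10**
Reactants: 23 5-methoxy-2-(trimethylsilyl)benzene-1,3-diol; 24 3-methyl-2-butenal
Product: 25 5-methoxy-2,2-dimethyl-8-(trimethylsilyl)-2H-chromen-7-ol
Conditions: 24 (1.05 equiv), pyridine, 110 °C
Reagents that add atoms: none
Why: Amine-mediated chromene annulation (Knoevenagel-type C-alkylation of the phenol by the enal, dehydration to an o-quinone methide, oxa-6π electrocyclisation); with C2 blocked by silicon only the two equivalent positions beside methoxy can react, so a single regioisomer should form.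

**Step 11**
Reactants: 25 5-methoxy-2,2-dimethyl-8-(trimethylsilyl)-2H-chromen-7-ol
Product: 26 5-methoxy-2,2-dimethyl-8-(trimethylsilyl)-2H-chromen-7-yl trifluoromethanesulfonate
Conditions: PhNTf2 (1.2 equiv), DBU, MeCN, rt
Reagents that add atoms: N-phenylbis(trifluoromethanesulfonimide), O=S(=O)(N(c1ccccc1)S(=O)(=O)C(F)(F)F)C(F)(F)F
Why: O-sulfonylation of the remaining phenol under non-acidic conditions gives the o-silylaryl triflate while preserving the aryl–silicon bond and the chromene.

**Step 12**
Reactants: 16 (1R,2S,6R)-3-methyl-2-(3-methylbut-2-en-1-yl)-6-phenylcyclohex-3-ene-1-carboxylic acid; 26 5-methoxy-2,2-dimethyl-8-(trimethylsilyl)-2H-chromen-7-yl trifluoromethanesulfonate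
Product: 28 (7-hydroxy-5-methoxy-2,2-dimethyl-2H-chromen-8-yl)[(1R,2S,6R)-3-methyl-2-(3-methylbut-2-en-1-yl)-6-phenylcyclohex-3-en-1-yl]methanone, via aryne 27 (not isolated)
Conditions: 26 (1.5 equiv), CsF (4 equiv), THF (0.02 M), sealed tube, 125 °C; aq NH4Cl
Reagents that add atoms: none
Why: Fluoride removes the C8 silyl group and triflate leaves from C7 to give aryne 27; the cesium carboxylate of 16 adds through oxygen to C7, and the resulting C8 aryl anion attacks the adjacent ester carbonyl through a four-membered transition state whose collapse gives the C8 ketone and the C7 phenoxide, protonated on work-up. The closest known reaction type is the fluoride-induced insertion of arynes into the C–O bond of carboxylic acids to give ortho-hydroxyaryl ketones. No ring is closed and no stereocentre is made. The step needs regioselective addition across C7–C8: the inductively withdrawing O1 on C8a distorts the aryne so that the nucleophile adds at the remote, less hindered C7 and charge builds at C8. It also needs acyl transfer to outrun protonation of the aryl anion, which the hot, dilute, aprotic medium should favour. C1 of the acid, which becomes alpha to the ketone, already holds its equatorial and more stable orientation (trans to phenyl, cis to the pseudoaxial prenyl), so the basic medium should not erode it.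

**Compound list**
1 | prenyl bromide | CC(C)=CCBr | starting material
2 | 1-propynylmagnesium bromide | CC#C[Mg]Br | starting material
3 | 6-methylhept-5-en-2-yne | CC#CCC=C(C)C | intermediate
4 | (E)-chlorobis(cyclopentadienyl)(6-methylhepta-2,5-dien-2-yl)zirconium | C/C(=C\CC=C(C)C)[Zr](Cl)(C1C=CC=C1)C1C=CC=C1 | intermediate
5 | (E)-2-iodo-6-methylhepta-2,5-diene | C/C(I)=C\CC=C(C)C | intermediate
6 | 3-phenylglutaric anhydride | O=C1CC(c2ccccc2)CC(=O)O1 | starting material
7 | (R)-5-methoxy-5-oxo-3-phenylpentanoic acid | COC(=O)C[C@H](c1ccccc1)CC(=O)O | intermediate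
8 | methyl (S)-5-chloro-5-oxo-3-phenylpentanoate | COC(=O)C[C@H](c1ccccc1)CC(=O)Cl | intermediate
9 | (Z)-(6-methylhepta-2,5-dien-2-yl)lithium | [Li]/C(C)=C/CC=C(C)C | intermediate
10 | (E)-(6-methylhepta-2,5-dien-2-yl)zinc chloride | Cl[Zn]/C(C)=C/CC=C(C)C | intermediate
11 | methyl (3R,6E)-6,10-dimethyl-5-oxo-3-phenylundeca-6,9-dienoate | COC(=O)C[C@H](c1ccccc1)CC(=O)/C(C)=C/CC=C(C)C | intermediate
12 | methyl (3R,5R,6E)-5-hydroxy-6,10-dimethyl-3-phenylundeca-6,9-dienoate | COC(=O)C[C@H](c1ccccc1)C[C@@H](O)/C(C)=C/CC=C(C)C | intermediate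
13 | (4R,6R)-6-[(2E)-6-methylhepta-2,5-dien-2-yl]-4-phenyloxan-2-one | O=C1C[C@H](c2ccccc2)C[C@H](/C(C)=C/CC=C(C)C)O1 | intermediate
14 | trimethyl{[(2R,4R)-2-[(2E)-6-methylhepta-2,5-dien-2-yl]-4-phenyl-3,4-dihydro-2H-pyran-6-yl]oxy}silane | C[Si](C)(C)OC1=C[C@H](c2ccccc2)C[C@H](/C(C)=C/CC=C(C)C)O1 | intermediate
15 | trimethylsilyl (1R,2S,6R)-3-methyl-2-(3-methylbut-2-en-1-yl)-6-phenylcyclohex-3-ene-1-carboxylate | C[Si](C)(C)OC(=O)[C@@H]1[C@H](CC=C(C)C)C(C)=CC[C@H]1c1ccccc1 | intermediate
16 | (1R,2S,6R)-3-methyl-2-(3-methylbut-2-en-1-yl)-6-phenylcyclohex-3-ene-1-carboxylic acid | OC(=O)[C@@H]1[C@H](CC=C(C)C)C(C)=CC[C@H]1c1ccccc1 | intermediate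
17 | 5-methoxyresorcinol | COc1cc(O)cc(O)c1 | starting material
18 | 5-methoxy-1,3-phenylene bis(N-isopropylcarbamate) | COc1cc(OC(=O)NC(C)C)cc(OC(=O)NC(C)C)c1 | intermediate
19 | 5-methoxy-1,3-phenylene bis[N-(tert-butyldimethylsilyl)-N-isopropylcarbamate] | COc1cc(OC(=O)N(C(C)C)[Si](C)(C)C(C)(C)C)cc(OC(=O)N(C(C)C)[Si](C)(C)C(C)(C)C)c1 | intermediate
20 | 2-lithio derivative of 19 | COc1cc(OC(=O)N(C(C)C)[Si](C)(C)C(C)(C)C)c([Li])c(OC(=O)N(C(C)C)[Si](C)(C)C(C)(C)C)c1 | intermediate
21 | 2-(trimethylsilyl) derivative of 19 | COc1cc(OC(=O)N(C(C)C)[Si](C)(C)C(C)(C)C)c([Si](C)(C)C)c(OC(=O)N(C(C)C)[Si](C)(C)C(C)(C)C)c1 | intermediate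
22 | 5-methoxy-2-(trimethylsilyl)-1,3-phenylene bis(N-isopropylcarbamate) | COc1cc(OC(=O)NC(C)C)c([Si](C)(C)C)c(OC(=O)NC(C)C)c1 | intermediate
23 | 5-methoxy-2-(trimethylsilyl)benzene-1,3-diol | COc1cc(O)c([Si](C)(C)C)c(O)c1 | intermediate
24 | 3-methyl-2-butenal | CC(C)=CC=O | starting material
25 | 5-methoxy-2,2-dimethyl-8-(trimethylsilyl)-2H-chromen-7-ol | COc1cc(O)c([Si](C)(C)C)c2OC(C)(C)C=Cc12 | intermediate
26 | 5-methoxy-2,2-dimethyl-8-(trimethylsilyl)-2H-chromen-7-yl trifluoromethanesulfonate | COc1cc(OS(=O)(=O)C(F)(F)F)c([Si](C)(C)C)c2OC(C)(C)C=Cc12 | intermediate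
27 | 5-methoxy-2,2-dimethyl-7,8-didehydro-2H-chromene (aryne) | COC1=CC#CC2=C1C=CC(C)(C)O2 | intermediate
28 | (7-hydroxy-5-methoxy-2,2-dimethyl-2H-chromen-8-yl)[(1R,2S,6R)-3-methyl-2-(3-methylbut-2-en-1-yl)-6-phenylcyclohex-3-en-1-yl]methanone | COc1cc(O)c(C(=O)[C@@H]2[C@H](CC=C(C)C)C(C)=CC[C@H]2c2ccccc2)c2c1C=CC(C)(C)O2 | target

**Step count.** Total: 12 steps. Longest linear sequence: 6 steps (1, 2, 4, 5, 6, 12, or equally 7 to 12).

**Steps most likely to fail**

Step 12. The C8 aryl anion may be protonated before it transfers the acyl group, leaving only the O-aryl ester, or the hindered carboxylate may add too slowly and the aryne be consumed by other paths. The fallback sets out from 17 and 16 and rejoins the route at 28. Bis-protection of 17 (MOMCl, i-Pr2NEt) gives 1-methoxy-3,5-bis(methoxymethoxy)benzene F1. Acid 16 is converted ((COCl)2, cat. DMF) into (1R,2S,6R)-3-methyl-2-(3-methylbut-2-en-1-yl)-6-phenylcyclohex-3-ene-1-carbonyl chloride F2. Lithiation of F1 between the two acetal oxygens (n-BuLi, THF, 0 °C) and acylation with F2 at −78 °C gives the bis(methoxymethyl) aryl ketone F3. Methanolic HCl frees the 2,6-dihydroxy-4-methoxyphenyl ketone F4. Annulation of F4 with 24 in pyridine then closes the pyran on either of its two equivalent hydroxyls and gives 28.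

Step 6. The rearrangement may stall because the boat transition state eclipses the alkene methyl with the silyloxy group and crowds the phenyl, or C-silylation may replace ketene acetal formation. The fallback sets out from 5 and rejoins at 16. Stille coupling of 5 with tributyl(vinyl)stannane (Pd(PPh3)4, DMF) gives (E)-β-ocimene F5. N-Acylation of lithiated (R)-4-benzyloxazolidin-2-one with cinnamoyl chloride gives (R)-4-benzyl-3-[(E)-cinnamoyl]oxazolidin-2-one F6. An Et2AlCl-promoted, auxiliary-controlled endo Diels–Alder reaction of F5 with F6 (CH2Cl2, −20 °C) gives the cyclohexenyl imide F7, which must be separated from its regioisomer. LiOH/H2O2 then removes the auxiliary and returns 16.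

Step 10. The C-silyl group may be lost from the very electron-rich ring on heating with amine, or a second annulation may give a bis-pyran. The fallback sets out from 23 and rejoins at 25. Mono-O-alkylation of 23 with 3-chloro-3-methylbut-1-yne (K2CO3, KI, CuCl2·2H2O (cat.), acetone) gives 5-methoxy-3-[(2-methylbut-3-yn-2-yl)oxy]-2-(trimethylsilyl)phenol F8. Heating F8 in o-xylene at 140 °C (aryl propargyl ether Claisen rearrangement, 1,5-hydrogen shift, oxa-6π electrocyclisation) builds the 2,2-dimethylchromene under neutral conditions and gives 25.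

**Further compounds**
F1 | step 12 | 1-methoxy-3,5-bis(methoxymethoxy)benzene | COCOc1cc(OC)cc(OCOC)c1
F2 | step 12 | (1R,2S,6R)-3-methyl-2-(3-methylbut-2-en-1-yl)-6-phenylcyclohex-3-ene-1-carbonyl chloride | ClC(=O)[C@@H]1[C@H](CC=C(C)C)C(C)=CC[C@H]1c1ccccc1
F3 | step 12 | [4-methoxy-2,6-bis(methoxymethoxy)phenyl][(1R,2S,6R)-3-methyl-2-(3-methylbut-2-en-1-yl)-6-phenylcyclohex-3-en-1-yl]methanone | COCOc1cc(OC)cc(OCOC)c1C(=O)[C@@H]1[C@H](CC=C(C)C)C(C)=CC[C@H]1c1ccccc1
F4 | step 12 | (2,6-dihydroxy-4-methoxyphenyl)[(1R,2S,6R)-3-methyl-2-(3-methylbut-2-en-1-yl)-6-phenylcyclohex-3-en-1-yl]methanone | COc1cc(O)c(C(=O)[C@@H]2[C@H](CC=C(C)C)C(C)=CC[C@H]2c2ccccc2)c(O)c1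
F5 | step 6 | (E)-β-ocimene, (3E)-3,7-dimethylocta-1,3,6-triene | C=C/C(C)=C/CC=C(C)C
F6 | step 6 | (R)-4-benzyl-3-[(E)-cinnamoyl]oxazolidin-2-one | O=C1OC[C@@H](Cc2ccccc2)N1C(=O)/C=C/c1ccccc1
F7 | step 6 | (R)-4-benzyl-3-{[(1R,2S,6R)-3-methyl-2-(3-methylbut-2-en-1-yl)-6-phenylcyclohex-3-en-1-yl]carbonyl}oxazolidin-2-one | O=C1OC[C@@H](Cc2ccccc2)N1C(=O)[C@@H]1[C@H](CC=C(C)C)C(C)=CC[C@H]1c1ccccc1
F8 | step 10 | 5-methoxy-3-[(2-methylbut-3-yn-2-yl)oxy]-2-(trimethylsilyl)phenol | COc1cc(O)c([Si](C)(C)C)c(OC(C)(C)C#C)c1
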